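**Strategy.** The farnesyl-type chain is cut between C1', the methylene on C3 of the pyranone ring, and the olefinic carbon C2'. The key step exploits the skipped-diene array C4=C3 (pyranone ring)–C1'H2–C2'=C3'(CH3): C1' is an activated allylic-type electrophile as a chloromethyl group, and the E-methyl-branched C2'=C3' olefin is the retron of syn-methylmetalation of a terminal alkyne. In one operation, carboalumination of enynol 6 followed by coupling of the alkenylalane with chloride 10 under zerovalent palladium catalysis forms C1'–C2', installs the C3' methyl and fixes the E geometry. The precursors are a C13 dienynol lacking that methyl and a 4-O-protected 3-(chloromethyl)coumarin.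

Key step: step 6

Remark: side-chain carbons are numbered C1' (on C3 of the coumarin) to C12' (bearing the benzoate). The 4-O-[2-(trimethylsilyl)ethyl] ether of the 4-hydroxycoumarin is treated as a vinylogous 2-(trimethylsilyl)ethyl ester and is assumed to fragment with fluoride as such esters do.

**Step 1**
Reactants: 1 geranyl bromide, (2E)-1-bromo-3,7-dimethylocta-2,6-diene; 2 1-(trimethylsilyl)propyne
Product: 5 (5E)-6,10-dimethylundeca-5,9-dien-1-yne, via lithiated silylpropyne 3 (not isolated), via silylated enyne 4 (not isolated)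
Conditions: 2, n-BuLi (1.1 equiv), THF, −78 °C; then 1, −78 °C to rt; then MeOH, K2CO3 (cat.), rt
Reagents that add atoms: none
Why: Propargylic lithiation of the silylpropyne and SN2 alkylation with the primary allylic bromide should join the two pieces at the propargylic carbon without touching the E olefin, and methanolysis of the C–Si bond in the same flask should free the terminal alkyne.

**Step 2**
Reactants: 5 (5E)-6,10-dimethylundeca-5,9-dien-1-yne
Product: 6 (2E,6E)-2,6-dimethylundeca-2,6-dien-10-yn-1-ol
Conditions: SeO2 (0.2 equiv), t-BuOOH (70% aq., 2.5 equiv), salicylic acid (0.1 equiv), CH2Cl2, 0 °C to rt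
Reagents that add atoms: selenium dioxide, O=[Se]=O (oxygen carrier); tert-butyl hydroperoxide, CC(C)(C)OO (terminal source of the oxygen)
Why: Catalytic Riley allylic oxidation (ene reaction, then [2,3]-sigmatropic shift) should hydroxylate the methyl trans to the chain on the less hindered terminal isopropylidene group, giving the E primary allylic alcohol.

**Step 3**
Reactants: 7 4-chloro-2-oxo-2H-chromene-3-carbaldehyde (4-chloro-3-formylcoumarin)
Product: 8 2-oxo-4-[2-(trimethylsilyl)ethoxy]-2H-chromene-3-carbaldehyde
Conditions: Me3SiCH2CH2OH (1.3 equiv), Et3N (1.5 equiv), DMAP (0.1 equiv), CH2Cl2, 0 °C to rt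
Reagents that add atoms: 2-(trimethylsilyl)ethanol, C[Si](C)(C)CCO
Why: Addition–elimination (vinylogous acyl substitution) at C4, which is activated by both the lactone carbonyl and the formyl group, should exchange chloride for the silylethoxy group.

**Step 4**
Reactants: 8 2-oxo-4-[2-(trimethylsilyl)ethoxy]-2H-chromene-3-carbaldehyde
Product: 9 3-(hydroxymethyl)-4-[2-(trimethylsilyl)ethoxy]-2H-chromen-2-one
Conditions: NaBH4, CeCl3·7H2O, EtOH/THF, −40 °C
Reagents that add atoms: none
Why: Luche 1,2-reduction should reduce the aldehyde quickly at low temperature in a near-neutral medium, before conjugate reduction or alkoxy exchange at C4 can occur, and the lactone should stay intact.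

**Step 5**
Reactants: 9 3-(hydroxymethyl)-4-[2-(trimethylsilyl)ethoxy]-2H-chromen-2-one
Product: 10 3-(chloromethyl)-4-[2-(trimethylsilyl)ethoxy]-2H-chromen-2-one
Conditions: N-chlorosuccinimide, PPh3, CH2Cl2, −20 to 0 °C
Reagents that add atoms: N-chlorosuccinimide, O=C1CCC(=O)N1Cl
Why: Appel-type chlorination through the alkoxyphosphonium salt should convert the primary alcohol into the chloride under neutral conditions that spare the acid-labile enol ether.

**Step 6**
Reactants: 6 (2E,6E)-2,6-dimethylundeca-2,6-dien-10-yn-1-ol; 10 3-(chloromethyl)-4-[2-(trimethylsilyl)ethoxy]-2H-chromen-2-one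
Product: 12 3-[(2E,6E,10E)-12-hydroxy-3,7,11-trimethyldodeca-2,6,10-trien-1-yl]-4-[2-(trimethylsilyl)ethoxy]-2H-chromen-2-one, via alkenylalane 11 (not isolated)
Conditions: 6 (1.2 equiv), Me3Al (3.5 equiv), Cp2ZrCl2 (0.25 equiv), CH2Cl2, 0 °C to rt; volatiles removed in vacuo; then 10 (1.0 equiv), Pd(PPh3)4 (5 mol%), THF, 0 °C to rt; aq. potassium sodium tartrate work-up
Reagents that add atoms: trimethylaluminium, C[Al](C)C
Why: Zirconium-catalysed syn-methylalumination of the terminal alkyne of 6 (Negishi carboalumination, the hydroxyl being capped first as its dimethylaluminium alkoxide) should place CH3 on the internal carbon (future C3') and aluminium on the terminal carbon (future C2'), giving alane 11 with E geometry. Zerovalent palladium should then insert into the C1'–Cl bond of 10 (an allylic chloride of the C3=C4 enol-ether double bond of the pyranone ring), take over the alkenyl group from aluminium, and form C1'–C2' by reductive elimination with retention of olefin geometry. The closest known reaction type is the one-pot carboalumination/palladium-catalysed coupling of alkenylalanes with benzylic and allylic chlorides, as used for isoprenoid chains and prenylated quinones. No ring is closed and no stereocentre is formed; the only stereochemical element, the E C2'=C3' double bond, is fixed by the syn addition. The step needs terminal regioselectivity in the alumination (secured by the unhindered terminal alkyne), transfer of the sp2 carbon in preference to methyl (secured by its faster transmetalation and by stripping excess Me3Al), and coupling at C1' rather than C4 of the allyl system (secured because C4 is fully substituted and attack there would break the enol-ether conjugation). The two trisubstituted olefins, the lactone and the silylethyl ether should not react with the alane at room temperature.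

**Step 7**
Reactants: 12 3-[(2E,6E,10E)-12-hydroxy-3,7,11-trimethyldodeca-2,6,10-trien-1-yl]-4-[2-(trimethylsilyl)ethoxy]-2H-chromen-2-one
Product: 13 (2E,6E,10E)-2,6,10-trimethyl-12-{2-oxo-4-[2-(trimethylsilyl)ethoxy]-2H-chromen-3-yl}dodeca-2,6,10-trien-1-yl benzoate
Conditions: BzCl (1.2 equiv), pyridine, DMAP (cat.), CH2Cl2, 0 °C
Reagents that add atoms: benzoyl chloride, O=C(Cl)c1ccccc1
Why: DMAP-catalysed acylation should esterify the only free hydroxyl, the primary allylic alcohol, while the 4-oxygen stays masked.

**Step 8**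
Reactants: 13 (2E,6E,10E)-2,6,10-trimethyl-12-{2-oxo-4-[2-(trimethylsilyl)ethoxy]-2H-chromen-3-yl}dodeca-2,6,10-trien-1-yl benzoate
Product: 14 E-omega-benzoyloxyferulenol, (2E,6E,10E)-12-(4-hydroxy-2-oxo-2H-chromen-3-yl)-2,6,10-trimethyldodeca-2,6,10-trien-1-yl benzoate
Conditions: TBAF (2 equiv), THF, 0 °C to rt; cold 0.5 M HCl wash
Reagents that add atoms: none
Why: Fluoride attack on silicon should trigger β-elimination of ethylene and release the 4-oxidocoumarin, a leaving group comparable to a carboxylate, as in the cleavage of 2-(trimethylsilyl)ethyl esters; the conditions are non-acidic, so the polyene should not cyclise and the alkyl benzoate should survive.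

**Compound list**
1 | geranyl bromide, (2E)-1-bromo-3,7-dimethylocta-2,6-diene | CC(C)=CCC/C(C)=C/CBr | starting material
2 | 1-(trimethylsilyl)propyne | CC#C[Si](C)(C)C | starting material
3 | [3-(trimethylsilyl)prop-2-yn-1-yl]lithium | [Li]CC#C[Si](C)(C)C | intermediate (not isolated)
4 | trimethyl[(5E)-6,10-dimethylundeca-5,9-dien-1-yn-1-yl]silane | CC(C)=CCC/C(C)=C/CCC#C[Si](C)(C)C | intermediate (not isolated)
5 | (5E)-6,10-dimethylundeca-5,9-dien-1-yne | CC(C)=CCC/C(C)=C/CCC#C | intermediate
6 | (2E,6E)-2,6-dimethylundeca-2,6-dien-10-yn-1-ol | C#CCC/C=C(\C)CC/C=C(\C)CO | intermediate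
7 | 4-chloro-2-oxo-2H-chromene-3-carbaldehyde | O=Cc1c(Cl)c2ccccc2oc1=O | starting material
8 | 2-oxo-4-[2-(trimethylsilyl)ethoxy]-2H-chromene-3-carbaldehyde | O=Cc1c(OCC[Si](C)(C)C)c2ccccc2oc1=O | intermediate
9 | 3-(hydroxymethyl)-4-[2-(trimethylsilyl)ethoxy]-2H-chromen-2-one | OCc1c(OCC[Si](C)(C)C)c2ccccc2oc1=O | intermediate
10 | 3-(chloromethyl)-4-[2-(trimethylsilyl)ethoxy]-2H-chromen-2-one | ClCc1c(OCC[Si](C)(C)C)c2ccccc2oc1=O | intermediate
11 | dimethyl{(1E,5E,9E)-11-[(dimethylalumanyl)oxy]-2,6,10-trimethylundeca-1,5,9-trien-1-yl}alumane | C[Al](C)/C=C(\C)CC/C=C(\C)CC/C=C(\C)CO[Al](C)C | intermediate (not isolated)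
12 | 3-[(2E,6E,10E)-12-hydroxy-3,7,11-trimethyldodeca-2,6,10-trien-1-yl]-4-[2-(trimethylsilyl)ethoxy]-2H-chromen-2-one | C/C(=C\CC/C(C)=C/Cc1c(OCC[Si](C)(C)C)c2ccccc2oc1=O)CC/C=C(\C)CO | intermediate
13 | (2E,6E,10E)-2,6,10-trimethyl-12-{2-oxo-4-[2-(trimethylsilyl)ethoxy]-2H-chromen-3-yl}dodeca-2,6,10-trien-1-yl benzoate | C/C(=C\CC/C(C)=C/Cc1c(OCC[Si](C)(C)C)c2ccccc2oc1=O)CC/C=C(\C)COC(=O)c1ccccc1 | intermediate
14 | E-omega-benzoyloxyferulenol, (2E,6E,10E)-12-(4-hydroxy-2-oxo-2H-chromen-3-yl)-2,6,10-trimethyldodeca-2,6,10-trien-1-yl benzoate | C/C(=C\CC/C(C)=C/Cc1c(O)c2ccccc2oc1=O)CC/C=C(\C)COC(=O)c1ccccc1 | target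

**Step count**
Total steps: 8. Longest linear sequence: 6 steps (7 → 8 → 9 → 10 → 12 → 13 → 14, steps 3 to 8).

**Steps most likely to fail**

Risk 1, step 6. In the one-pot coupling, methyl transfer from residual methylaluminium species and Lewis-acid-induced ionisation of chloride 10 may outrun alkenyl transfer, and any regiochemical leakage of the alumination would be carried into the product. The fallback sets out from 6 and 10 and comes back at 12. The same carboalumination of 6 would be quenched with I2 to give the isolable vinyl iodide (2E,6E,10E)-11-iodo-2,6,10-trimethylundeca-2,6,10-trien-1-ol F1, which can be purified. Chloride 10 would be converted with Zn dust and LiCl in THF into the zinc reagent chloro({2-oxo-4-[2-(trimethylsilyl)ethoxy]-2H-chromen-3-yl}methyl)zinc F2. A Negishi coupling of F1 with excess F2 (Pd(OAc)2, SPhos, THF, rt) should then form the same C1'–C2' bond with reversed polarity and give 12.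

Risk 2, step 2. The allylic oxidation may not discriminate cleanly between the terminal and the internal trisubstituted olefin, may run on to the enal, and may touch the propargylic methylene. The fallback sets out from 5 and comes back at 6. Terminal-selective bromohydrin formation (NBS, THF/H2O, 0 °C) should give racemic (6E)-3-bromo-2,6-dimethylundec-6-en-10-yn-2-ol F3. K2CO3 in MeOH should close it to racemic 2,2-dimethyl-3-[(3E)-3-methyloct-3-en-7-yn-1-yl]oxirane F4. H5IO6 in Et2O/THF should cleave the epoxide to (4E)-4-methylnon-4-en-8-ynal F5. Wittig olefination with the stabilised ylide Ph3P=C(CH3)CO2Et (CH2Cl2, rt) should give ethyl (2E,6E)-2,6-dimethylundeca-2,6-dien-10-ynoate F6 with the E geometry, and i-Bu2AlH (CH2Cl2, −78 °C) should reduce the ester to 6.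

Risk 3, step 8. Basic fluoride and adventitious hydroxide may cleave or transesterify the benzoate, or attack the lactone, in competition with the β-silyl fragmentation. The fallback sets out from 12 and comes back at 14. The silylethyl group would be removed first, before any ester is present (TBAF, THF), to give 4-hydroxy-3-[(2E,6E,10E)-12-hydroxy-3,7,11-trimethyldodeca-2,6,10-trien-1-yl]-2H-chromen-2-one F7. Exhaustive benzoylation (BzCl, pyridine, DMAP) should give the dibenzoate 3-[(2E,6E,10E)-12-(benzoyloxy)-3,7,11-trimethyldodeca-2,6,10-trien-1-yl]-2-oxo-2H-chromen-4-yl benzoate F8. The enol benzoate on C4, a vinylogous mixed anhydride, should then be cleaved selectively by aminolysis with pyrrolidine (1.1 equiv, THF, 0 °C), leaving the alkyl benzoate and giving 14.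

**Further compounds**
F1 | step 6 | (2E,6E,10E)-11-iodo-2,6,10-trimethylundeca-2,6,10-trien-1-ol | I/C=C(\C)CC/C=C(\C)CC/C=C(\C)CO
F2 | step 6 | chloro({2-oxo-4-[2-(trimethylsilyl)ethoxy]-2H-chromen-3-yl}methyl)zinc | Cl[Zn]Cc1c(OCC[Si](C)(C)C)c2ccccc2oc1=O
F3 | step 2 | (6E)-3-bromo-2,6-dimethylundec-6-en-10-yn-2-ol (racemic) | CC(C)(O)C(Br)CC/C(C)=C/CCC#C
F4 | step 2 | 2,2-dimethyl-3-[(3E)-3-methyloct-3-en-7-yn-1-yl]oxirane (racemic) | CC1(C)OC1CC/C(C)=C/CCC#C
F5 | step 2 | (4E)-4-methylnon-4-en-8-ynal | O=CCC/C(C)=C/CCC#C
F6 | step 2 | ethyl (2E,6E)-2,6-dimethylundeca-2,6-dien-10-ynoate | CCOC(=O)/C(C)=C/CC/C(C)=C/CCC#C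
F7 | step 8 | 4-hydroxy-3-[(2E,6E,10E)-12-hydroxy-3,7,11-trimethyldodeca-2,6,10-trien-1-yl]-2H-chromen-2-one | C/C(=C\CC/C(C)=C/Cc1c(O)c2ccccc2oc1=O)CC/C=C(\C)CO
F8 | step 8 | 3-[(2E,6E,10E)-12-(benzoyloxy)-3,7,11-trimethyldodeca-2,6,10-trien-1-yl]-2-oxo-2H-chromen-4-yl benzoate | C/C(=C\CC/C(C)=C/Cc1c(OC(=O)c2ccccc2)c2ccccc2oc1=O)CC/C=C(\C)COC(=O)c1ccccc1
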